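**Retrosynthetic overview**

- Kericembrenolide D ⇒ open-chain C14 primary alcohol carrying a 3-(acetoxymethyl)butenolide. The 14-membered ring closes last, by a visible-light C14–H abstraction / radical addition–elimination that forms C1–C14, sets C1 and C14, and reveals the exo-methylene.
- The C14 carbinol carbon ⇒ terminal (E)-methyl of the chain (allylic oxidation, methylenation, hydroboration).
- The butenolide (first ring) ⇒ ring-closing metathesis of the 2-(acetoxymethyl)acrylate of a C2 vinyl carbinol, itself from a terminal acetonide.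
- C5–C6 bond, (E)-C3=C4 and the C6 stereocentre ⇒ [2,3]-Wittig rearrangement of a geranyl ether, relaying chirality from a temporary C3 carbinol.
- C3 carbinol ⇒ (R)-glyceraldehyde acetonide (the only chiral material; supplies C2) + isopropenylmagnesium bromide; geranyl bromide supplies C6–C13.

Assumptions: cembrane numbering is used (C2 = lactone O–CH, C6 = CH–OAc, C14 = CH–OH, C1 = ring-fusion CH; the target is 1S,2S,6S,14S with a trans-fused lactone). (R)-Glyceraldehyde acetonide (from D-mannitol) is taken as purchasable.

**Step 1**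
Reactants: 1 (R)-2,3-O-isopropylideneglyceraldehyde; 2 isopropenylmagnesium bromide
Product: 3 (S)-1-[(R)-2,2-dimethyl-1,3-dioxolan-4-yl]-2-methylprop-2-en-1-ol (anti)
Conditions: 2 (1.3 equiv), THF, −78 °C; chromatography to remove the minor syn epimer
Reagents that add atoms: isopropenylmagnesium bromide, C=C(C)[Mg]Br
Why: Felkin–Anh Grignard addition to the α-alkoxy aldehyde; the purchased dioxolane centre sets the new carbinol anti (3S, roughly 4:1 expected), and this centre is only a relay that is consumed in step 3.

**Step 2**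
Reactants: 3; 4 geranyl bromide [(E)-1-bromo-3,7-dimethylocta-2,6-diene]
Product: 5 (R)-4-[(S)-1-(geranyloxy)-2-methylprop-2-en-1-yl]-2,2-dimethyl-1,3-dioxolane
Conditions: NaH, Bu4NI (cat.), THF/DMF, 0 °C → rt
Reagents that add atoms: geranyl bromide, CC(C)=CCC/C(C)=C/CBr
Why: Williamson etherification (SN2 at the primary allylic bromide); no stereocentre is touched.

**Step 3**
Reactants: 5
Product: 6 (1E,4S,5E)-1-[(4S)-2,2-dimethyl-1,3-dioxolan-4-yl]-2,6,10-trimethylundeca-1,5,9-trien-4-ol
Conditions: n-BuLi (1.5 equiv), THF, −78 → −30 °C; aq. NH4Cl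
Reagents that add atoms: none
Why: [2,3]-Wittig rearrangement after deprotonation at the less substituted α-oxy allylic CH2 (geranyl); in the five-membered envelope transition state the dioxolanyl group is pseudo-equatorial (E-C3=C4) and the vinyl group is exo, away from the C4 methyl, so the C3–O chirality is transferred suprafacially to the new carbinol C6 (S) while the geranyl E-olefin is kept.

**Step 4**
Reactants: 6
Product: 7 the C6 acetate of 6
Conditions: Ac2O, pyridine, DMAP (cat.), CH2Cl2, 0 °C → rt
Reagents that add atoms: acetic anhydride, CC(=O)OC(C)=O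
Why: Standard acylation of the only free hydroxyl; it installs the final C6 acetate and makes the C6–H poorly hydridic for step 14.

**Step 5**
Reactants: 7
Product: 8 (2S,3E,6S,7E)-6-acetoxy-4,8,12-trimethyltrideca-3,7,11-triene-1,2-diol
Conditions: 80% aq. AcOH, rt
Reagents that add atoms: none
Why: Mild acid hydrolysis of the terminal acetonide; the acetate and the trisubstituted olefins are stable.

**Step 6**
Reactants: 8
Product: 9 (2S,3E,6S,7E)-6-acetoxy-2-hydroxy-4,8,12-trimethyltrideca-3,7,11-trienal (used crude)
Conditions: TEMPO (10 mol%), PhI(OAc)2 (1.1 equiv), CH2Cl2, 0 °C → rt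
Reagents that add atoms: none
Why: Oxoammonium (TEMPO) oxidation is sterically selective for the primary over the secondary alcohol and is non-basic, so C2 is not epimerised.

**Step 7**
Reactants: 9
Product: 10 (3R,4E,7S,8E)-3-hydroxy-5,9,13-trimethyltetradeca-1,4,8,12-tetraen-7-yl acetate (C2 vinyl carbinol; the descriptor changes only through CIP priorities)
Conditions: CH2Br2, Zn, TiCl4 (Takai–Lombardo reagent), THF–CH2Cl2, 0 °C → rt
Reagents that add atoms: dibromomethane, BrCBr
Why: Takai–Lombardo methylenation is non-basic and aldehyde-selective, tolerates the free OH (as a Ti alkoxide) and the acetate, and does not epimerise the α-centre.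

**Step 8**
Reactants: 11 2-(bromomethyl)acrylic acid
Product: 12 2-(acetoxymethyl)acrylic acid
Conditions: NaOAc (3 equiv), AcOH, 60 °C
Reagents that add atoms: sodium acetate, CC(=O)[O-].[Na+]
Why: Acetate displaces the allylic bromide; SN2 and SN2′ give the same product in this symmetrical allyl system.

**Step 9**
Reactants: 10; 12
Product: 13 (3R,4E,7S,8E)-7-acetoxy-5,9,13-trimethyltetradeca-1,4,8,12-tetraen-3-yl 2-(acetoxymethyl)acrylate
Conditions: EDC·HCl, DMAP (5 mol%), CH2Cl2, 0 °C
Reagents that add atoms: 2-(acetoxymethyl)acrylic acid (12), C=C(COC(C)=O)C(=O)O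
Why: Steglich esterification at oxygen, with retention at C2; DMAP is kept catalytic and cold to limit SN2′ attack on the allylic acetate.

**Step 10**
Reactants: 13
Product: 14 [(5S)-5-{(1E,4S,5E)-4-acetoxy-2,6,10-trimethylundeca-1,5,9-trien-1-yl}-2-oxo-2,5-dihydrofuran-3-yl]methyl acetate
Conditions: Hoveyda–Grubbs II (5 mol%), toluene (5 mM), 80 °C
Reagents that add atoms: none
Why: Ring-closing metathesis between the only monosubstituted vinyl group and the acrylate forms the butenolide (ethylene lost); the trisubstituted olefins are inert and C2 is untouched.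

**Step 11**
Reactants: 14
Product: 15 the (E)-enal of 14, with the terminal (E)-methyl oxidised to CHO: side chain (1E,4S,5E,9E)-4-acetoxy-2,6,10-trimethyl-11-oxoundeca-1,5,9-trien-1-yl
Conditions: SeO2 (0.5 equiv), t-BuOOH, CH2Cl2, rt; then MnO2, CH2Cl2, rt
Reagents that add atoms: selenium dioxide, O=[Se]=O, with tert-butyl hydroperoxide, CC(C)(C)OO (oxygen source)
Why: SeO2 allylic oxidation (ene/[2,3]) is E-selective for the terminal gem-dimethyl olefin, the most electron-rich one (the other two are deactivated by adjacent acyloxy groups); MnO2 takes the allylic alcohol on to the enal.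

**Step 12**
Reactants: 15
Product: 16 the terminal 1,3-diene: side chain (1E,4S,5E,9E)-4-acetoxy-2,6,10-trimethyldodeca-1,5,9,11-tetraen-1-yl
Conditions: CH2Br2, Zn, TiCl4, THF–CH2Cl2, 0 °C
Reagents that add atoms: dibromomethane, BrCBr
Why: Takai–Lombardo methylenation of the enal under non-basic conditions spares the base-sensitive γ-alkenyl butenolide and the two acetates.

**Step 13**
Reactants: 16
Product: 17 the open-chain C14 alcohol: side chain (1E,4S,5E,9E)-4-acetoxy-12-hydroxy-2,6,10-trimethyldodeca-1,5,9-trien-1-yl on the (5S)-3-(acetoxymethyl)butenolide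
Conditions: 9-BBN (1.2 equiv), THF, 0 °C → rt; then 30% H2O2, pH 7 phosphate buffer, 0 °C
Reagents that add atoms: hydrogen peroxide, OO (9-BBN adds only H/B)
Why: 9-BBN hydroborates only the terminal vinyl of the diene, anti-Markovnikov; trisubstituted and electron-poor olefins, esters and the lactone are inert, and buffered oxidation spares the butenolide.

**Step 14**
Reactants: 17
Product: 18 kericembrenolide D (1S,2S,6S,14S), with acetic acid as by-product
Conditions: Ir[dF(CF3)ppy]2(dtbbpy)PF6 (2 mol%), quinuclidine (20 mol%), n-Bu4N·H2PO4 (25 mol%), MeCN (1 mM), 450 nm LEDs, 25 °C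
Reagents that add atoms: none
Why: Proposed new method: a photoredox/HAT radical SN2′ macrocyclisation. The quinuclidinium radical cation (from Ir(III)* oxidation) abstracts the phosphate-H-bond-activated carbinol C14–H; the nucleophilic α-hydroxyalkyl radical adds 14-exo to the butenolide β-carbon C1, anti to the C2 side chain (trans-lactone, 1S); Ir(II) reduces the α-lactone radical to the enolate, which expels acetate (E1cB) to give the exo-methylene in a redox-neutral cycle. C14 is expected to be S from an open transition state with no metal bridging O14 and C17: the carbinol H eclipses the C15–CH2OAc group (allylic strain), the C13 chain points to the open C2–H side and the OH sits over the lactone carbonyl. Closest known reactions: H-bond-assisted α-C–H alkylation of alcohols with acrylates, photoredox radical allylation with Baylis–Hillman acetates, and radical macrocyclisation onto acrylates.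

**Compound list**

1 | (R)-2,3-O-isopropylideneglyceraldehyde | O=C[C@H]1COC(C)(C)O1 | starting material
2 | isopropenylmagnesium bromide | C=C(C)[Mg]Br | starting material
3 | (S)-1-[(R)-2,2-dimethyl-1,3-dioxolan-4-yl]-2-methylprop-2-en-1-ol | C=C(C)[C@H](O)[C@H]1COC(C)(C)O1 | intermediate
4 | geranyl bromide | CC(C)=CCC/C(C)=C/CBr | starting material
5 | geranyl ether of 3 | C=C(C)[C@H](OC/C=C(\C)CCC=C(C)C)[C@H]1COC(C)(C)O1 | intermediate
6 | (1E,4S,5E)-1-[(4S)-2,2-dimethyl-1,3-dioxolan-4-yl]-2,6,10-trimethylundeca-1,5,9-trien-4-ol | CC(C)=CCC/C(C)=C/[C@@H](O)C/C(C)=C/[C@H]1COC(C)(C)O1 | intermediate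
7 | acetate of 6 | CC(C)=CCC/C(C)=C/[C@@H](OC(C)=O)C/C(C)=C/[C@H]1COC(C)(C)O1 | intermediate
8 | (2S,3E,6S,7E)-6-acetoxy-4,8,12-trimethyltrideca-3,7,11-triene-1,2-diol | CC(C)=CCC/C(C)=C/[C@@H](OC(C)=O)C/C(C)=C/[C@H](O)CO | intermediate
9 | (2S,3E,6S,7E)-6-acetoxy-2-hydroxy-4,8,12-trimethyltrideca-3,7,11-trienal | CC(C)=CCC/C(C)=C/[C@@H](OC(C)=O)C/C(C)=C/[C@H](O)C=O | intermediate
10 | (3R,4E,7S,8E)-3-hydroxy-5,9,13-trimethyltetradeca-1,4,8,12-tetraen-7-yl acetate | CC(C)=CCC/C(C)=C/[C@@H](OC(C)=O)C/C(C)=C/[C@H](O)C=C | intermediate
11 | 2-(bromomethyl)acrylic acid | C=C(CBr)C(=O)O | starting material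
12 | 2-(acetoxymethyl)acrylic acid | C=C(COC(C)=O)C(=O)O | intermediate
13 | 2-(acetoxymethyl)acrylate ester of 10 | CC(C)=CCC/C(C)=C/[C@@H](OC(C)=O)C/C(C)=C/[C@H](OC(=O)C(=C)COC(C)=O)C=C | intermediate
14 | (5S)-3-(acetoxymethyl)-5-[(1E,4S,5E)-4-acetoxy-2,6,10-trimethylundeca-1,5,9-trien-1-yl]furan-2(5H)-one | CC(C)=CCC/C(C)=C/[C@@H](OC(C)=O)C/C(C)=C/[C@@H]1OC(=O)C(COC(C)=O)=C1 | intermediate
15 | terminal (E)-enal of 14 | O=C/C(C)=C/CC/C(C)=C/[C@@H](OC(C)=O)C/C(C)=C/[C@@H]1OC(=O)C(COC(C)=O)=C1 | intermediate
16 | terminal 1,3-diene | C=C/C(C)=C/CC/C(C)=C/[C@@H](OC(C)=O)C/C(C)=C/[C@@H]1OC(=O)C(COC(C)=O)=C1 | intermediate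
17 | open-chain C14 primary alcohol | OCC/C(C)=C/CC/C(C)=C/[C@@H](OC(C)=O)C/C(C)=C/[C@@H]1OC(=O)C(COC(C)=O)=C1 | intermediate
18 | kericembrenolide D | C=C1C(=O)O[C@H]2/C=C(\C)C[C@H](OC(C)=O)/C=C(\C)CC/C=C(\C)C[C@H](O)[C@H]12 | target

**Totals**

Total step count: 14. Longest linear sequence: 13 (steps 1–7 and 9–14; step 8 is a one-step side branch).

**Three steps most likely to fail**

1. Step 14 (proposed new macrocyclisation). Risks are competing allylic C–H abstraction, amine-induced isomerisation of the γ-alkenyl butenolide, and the C1/C14 diastereoselectivity.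
   Fallback (known chemistry): oxidise 17 to the C14 aldehyde (Dess–Martin) and close the ring by a two-electron Barbier-type allylation. Either use Pd(0)/InI umpolung of the allylic acetate, or make the bromide analogue from 11 and use a CrCl2 Nozaki–Hiyama closure. The metal-bridged chair transition state should give the 14-epimer, which is corrected by Mitsunobu inversion (HCO2H, then mild formate cleavage).

2. Step 3 ([2,3]-Wittig). Risks are E/Z erosion at the new C3=C4 bond from A(1,2) strain with the C4 methyl, and imperfect deprotonation regioselectivity; either would also erode C6.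

3. Steps 6–7 (α-hydroxy-β,γ-unsaturated aldehyde 9 and its methylenation). Risks are enolisation or conjugation and dimerisation of 9.
   Fallback: carry C6–OH as a TBS ether instead of the acetate, convert the diol to the terminal epoxide, and homologate it with dimethylsulfonium methylide to the vinyl carbinol. Exchange TBS for acetate after the metathesis.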